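**Retrosynthetic overview**

- Target (labdane numbering): a trans-decalin with 4β-CO2H (C19), 8α-CO2H (C17) and a 9β-CH2CH2 chain ending in a 3-alkylbut-2-en-4-olide (C13=C14, C15–O–C16=O). The last disconnection is C13=C14, closed by an intramolecular Horner–Wadsworth–Emmons reaction that forms the lactone ring, run in one flask with a radical C11–C12 bond formation.
- Enabling feature: C13 is α to the lactone carbonyl C16 and bonded to the side-chain CH2 (C12), while C14 is tied back to C16 through C15–O. C13 can therefore be generated as a phosphonate carbanion by radical addition at C12 of a 2-phosphonoacrylate whose ester alcohol is glycolaldehyde (C14–C15).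
- The radical partner is the C12 redox-active ester of a 13,14,15,16-tetranorlabdane-12,17,19-triacid. Its C12 and C17 carboxyls sit 1,5 to each other on C9 and C8, so a six-membered anhydride singles out C12 and no protecting group is needed.
- That glutaric acid motif is what ozonolysis of a cyclohexenone leaves. The enone is ring C of a 12-oxopodocarp-13-ene (podocarpane C14 = labdane C17), reached from (+)-podocarpic acid by Birch reduction (sets C8), Li/NH3 (sets C9) and regioselective dehydrogenation.
- Ring order: rings A and B with C4, C5 and C10 come from the chiral pool; aromatic ring C is reduced, then cleaved (step 6); a transient anhydride ring follows (step 7); the butenolide ring is closed last (step 10).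

Key step: step 10

Assumption: natural (+)-podocarpic acid and allyl diethylphosphonoacetate are purchased. Bicyclic compounds carry labdane numbering and tricyclic ones podocarpane numbering.

**Route**

Step 1
Reactants: 1 (+)-podocarpic acid (12-hydroxypodocarpa-8,11,13-trien-19-oic acid; 4β-CO2H, 5α-H, 10β-CH3)
Product: 2 O-methylpodocarpic acid (12-methoxypodocarpa-8,11,13-trien-19-oic acid)
Conditions: Me2SO4 (1.2 equiv), 2 M aq. NaOH, 0 → 25 °C; then aq. HCl
Reagents that add atoms: dimethyl sulfate, COS(=O)(=O)OC
Why: Williamson etherification; in water the phenoxide should be methylated much faster than the hindered, solvated C19 carboxylate, so the free acid needed for the next step is kept and no stereocentre is touched.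

Step 2
Reactants: 2 O-methylpodocarpic acid
Product: 5 12-oxo-8β-podocarp-9(11)-en-19-oic acid, via dienol ether 3 (not isolated), via β,γ-enone 4 (not isolated)
Conditions: Li, NH3(l), THF, t-BuOH, −78 → −33 °C; MeOH; then 3 M HCl, MeOH/THF, 60 °C
Reagents that add atoms: water, O
Why: Birch reduction of the anisole ring C (the lithium carboxylate is inert) should give the 1,4-diene that keeps the tetrasubstituted C8=C9 bond, and acid hydrolysis of the enol ether with conjugation into C9=C11 protonates C8 under thermodynamic control, placing C14 equatorial on ring B and away from the axial C10 methyl (8β-H).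

Step 3
Reactants: 5 12-oxo-8β-podocarp-9(11)-en-19-oic acid
Product: 6 12-oxo-8β,9α-podocarpan-19-oic acid (trans-anti-trans)
Conditions: Li (3 equiv), NH3(l), THF, −78 °C; NH4Cl
Reagents that add atoms: none
Why: dissolving-metal conjugate reduction of the enone; the C9 carbanion should be protonated axially on the α face, anti to the C10 methyl, giving the more stable trans B/C junction (9α-H) before the enolate is quenched to the ketone.

Step 4
Reactants: 6 12-oxo-8β,9α-podocarpan-19-oic acid
Product: 7 trimethylsilyl 12-(trimethylsilyloxy)-8β,9α-podocarp-12-en-19-oate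
Conditions: LDA (2.3 equiv), TMSCl (3 equiv), THF, −78 °C; non-aqueous work-up
Reagents that add atoms: chlorotrimethylsilane, C[Si](C)(C)Cl
Why: kinetic deprotonation with internal silyl trapping should go to C13, because C11 is shielded by C1 and the C10 methyl and the C12(13) enol is also the preferred one in a trans-fused 2-decalone-type ring; the acid is carried as its silyl ester.

Step 5
Reactants: 7 trimethylsilyl 12-(trimethylsilyloxy)-8β,9α-podocarp-12-en-19-oate
Product: 8 12-oxo-8β,9α-podocarp-13-en-19-oic acid
Conditions: Pd(OAc)2 (10 mol%), O2 (1 atm), DMSO, 25 °C; dilute aq. HCl work-up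
Reagents that add atoms: none
Why: Saegusa–Ito oxidation; palladation at C13 and β-hydride loss from C14 should give the C13=C14 enone while dioxygen turns over the palladium, the silyl ester is lost on aqueous work-up, and any C11 regioisomer of 7 would only return enone 5, which can be recycled through step 3.

Step 6
Reactants: 8 12-oxo-8β,9α-podocarp-13-en-19-oic acid
Product: 11 13,14,15,16-tetranor-8βH-labdane-12,17,19-trioic acid, via ozonide 9 (not isolated), via α-keto acid 10 (not isolated)
Conditions: O3, EtOAc/CH2Cl2, −78 °C; then 30% H2O2, AcOH/H2O, 25 → 50 °C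
Reagents that add atoms: ozone, [O-][O+]=O; hydrogen peroxide, OO
Why: ozonolysis of the enone alkene with oxidative work-up should turn C14 into the C8 carboxyl (labdane C17) and leave an α-keto acid that hydrogen peroxide decarboxylates to the C12 acid, the classical enone-to-nor-diacid degradation; C8 and C9 are untouched and C8 already carries its carboxyl equatorially.

Step 7
Reactants: 11 13,14,15,16-tetranor-8βH-labdane-12,17,19-trioic acid
Product: 13 12-(1,3-dioxoisoindolin-2-yl) ester of triacid 11 (C17 and C19 acids free), via cyclic anhydride 12 (not isolated)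
Conditions: N,N'-diisopropylcarbodiimide (1.05 equiv), N-hydroxyphthalimide (1.1 equiv), DMAP (5 mol%), THF, 0 → 25 °C
Reagents that add atoms: N-hydroxyphthalimide, O=C1c2ccccc2C(=O)N1O
Why: carbodiimide dehydration should close the 1,5-diacid (C12/C17) to the six-membered anhydride, which N-hydroxyphthalimide opens at the less hindered, CH2-flanked C12 carbonyl; the axial, neopentyl C19 acid is too hindered to be activated.

Step 8
Reactants: 14 allyl diethylphosphonoacetate
Product: 16 allyl 2-(diethoxyphosphoryl)acrylate, via hydroxymethyl adduct 15 (not isolated)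
Conditions: (CH2O)n (2 equiv), piperidine (10 mol%), AcOH (10 mol%), toluene, 80 °C; then TsOH·H2O (5 mol%), reflux, Dean–Stark
Reagents that add atoms: formaldehyde (as paraformaldehyde), C=O
Why: Knoevenagel condensation with formaldehyde; amine-catalysed hydroxymethylation of the phosphonoacetate is followed by acid-catalysed dehydration with azeotropic removal of water, an order that avoids Michael addition of unreacted phosphonoacetate to the product.

Step 9
Reactants: 16 allyl 2-(diethoxyphosphoryl)acrylate
Product: 18 2-oxoethyl 2-(diethoxyphosphoryl)acrylate, via ozonide 17 (not isolated)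
Conditions: O3 (1 equiv, Sudan red 7B end point), CH2Cl2, −78 °C; then Me2S, −78 → 25 °C; used at once
Reagents that add atoms: ozone, [O-][O+]=O
Why: ozone is an electrophile and should cleave the monosubstituted allyl alkene well before the alkene that carries both the phosphoryl and the ester group, and reduction of the ozonide with dimethyl sulfide gives the glycolaldehyde ester.

Step 10
Reactants: 13 12-(1,3-dioxoisoindolin-2-yl) ester of triacid 11; 18 2-oxoethyl 2-(diethoxyphosphoryl)acrylate
Product: 20 (1S,4aR,5S,6R,8aR)-1,4a-dimethyl-5-[2-(2-oxo-2,5-dihydrofuran-3-yl)ethyl]decahydronaphthalene-1,6-dicarboxylic acid (8βH-labd-13-en-16,15-olide-17,19-dioic acid), via phosphonate adduct 19 (not isolated)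
Conditions: Ru(bpy)3(PF6)2 (1 mol%), Hantzsch ester (1.5 equiv), 18 (1.5 equiv), DMA, blue LEDs, 25 °C; then LiCl (6 equiv), DBU (6 equiv), 0 → 25 °C; aq. HCl work-up
Reagents that add atoms: none
Why: Proposed new method: the photoreduced ruthenium complex (Hantzsch ester as terminal reductant) transfers one electron to the N-acyloxyphthalimide of 13, which loses phthalimide anion and CO2 to give the primary C11 radical; this adds to the CH2 terminus (future C12) of the doubly activated alkene of 18, the C13 radical is reduced and protonated to phosphonoacetate 19, and LiCl/DBU then generates the C13 carbanion, which attacks the C14 aldehyde held five atoms away and expels diethyl phosphate through the oxaphosphetane to form C13=C14. The closest known reaction types are the photoredox decarboxylative Giese addition of redox-active esters, the conjugate addition/intramolecular Horner–Wadsworth–Emmons annulation of 2-phosphonoacrylates and the intramolecular Horner–Wadsworth–Emmons route to butenolides from phosphonoacetates of α-hydroxy ketones; their merger on a glycolaldehyde ester is the untested part. The single ring formed, the lactone C13–C14–C15–O–C16, closes by 5-exo-trig attack of C13 on the aldehyde carbon C14, and the ring forces the Z arrangement of C16 and C15 about the new alkene. No stereocentre is created in 20 (the C13 centre of 19 is a mixture and is erased), and C8, α to a carboxylate, is not deprotonated by DBU and already holds its carboxyl equatorially. The step needs chemoselectivity for the radical precursor over the free C17 and C19 acids, secured because only the phthalimide ester is reducible under net-reductive conditions, and for the alkene over the aldehyde of 18, secured by the nucleophilic character of the alkyl radical. It also needs ring closure to outrun Michael addition of the carbanion to residual 18, which the short tether and the reactive aldehyde should secure.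

**Compound list**

1 | (+)-podocarpic acid (12-hydroxypodocarpa-8,11,13-trien-19-oic acid) | C[C@]12CCC[C@](C)(C(=O)O)[C@@H]1CCc1ccc(O)cc12 | starting material
2 | O-methylpodocarpic acid (12-methoxypodocarpa-8,11,13-trien-19-oic acid) | C[C@]12CCC[C@](C)(C(=O)O)[C@@H]1CCc1ccc(OC)cc12 | intermediate
3 | 12-methoxypodocarpa-8,12-dien-19-oic acid (dienol ether) | C[C@]12CCC[C@](C)(C(=O)O)[C@@H]1CCC1=C2CC(OC)=CC1 | intermediate
4 | 12-oxopodocarp-8-en-19-oic acid (β,γ-enone) | C[C@]12CCC[C@](C)(C(=O)O)[C@@H]1CCC1=C2CC(=O)CC1 | intermediate
5 | 12-oxo-8β-podocarp-9(11)-en-19-oic acid | C[C@]12CCC[C@](C)(C(=O)O)[C@@H]1CC[C@H]1CCC(=O)C=C12 | intermediate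
6 | 12-oxo-8β,9α-podocarpan-19-oic acid | C[C@]12CCC[C@](C)(C(=O)O)[C@@H]1CC[C@H]1CCC(=O)C[C@@H]12 | intermediate
7 | trimethylsilyl 12-(trimethylsilyloxy)-8β,9α-podocarp-12-en-19-oate | C[C@]12CCC[C@](C)(C(=O)O[Si](C)(C)C)[C@@H]1CC[C@H]1CC=C(O[Si](C)(C)C)C[C@@H]12 | intermediate
8 | 12-oxo-8β,9α-podocarp-13-en-19-oic acid | C[C@]12CCC[C@](C)(C(=O)O)[C@@H]1CC[C@H]1C=CC(=O)C[C@@H]12 | intermediate
9 | 13,14-ozonide (1,2,4-trioxolane) of 8 | C[C@]12CCC[C@](C)(C(=O)O)[C@@H]1CC[C@H]1C3OC(OO3)C(=O)C[C@@H]12 | intermediate
10 | 12-oxo-13,14-seco-8β,9α-podocarpane-13,14,19-trioic acid (α-keto acid) | C[C@]12CCC[C@](C)(C(=O)O)[C@@H]1CC[C@@H](C(=O)O)[C@@H]2CC(=O)C(=O)O | intermediate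
11 | 13,14,15,16-tetranor-8βH-labdane-12,17,19-trioic acid [(1S,4aR,5S,6R,8aR)-5-(carboxymethyl)-1,4a-dimethyldecahydronaphthalene-1,6-dicarboxylic acid] | C[C@]12CCC[C@](C)(C(=O)O)[C@@H]1CC[C@@H](C(=O)O)[C@@H]2CC(=O)O | intermediate
12 | 12,17-cyclic anhydride of triacid 11 (trans-fused six-membered anhydride, C19 acid free) | C[C@]12CCC[C@](C)(C(=O)O)[C@@H]1CC[C@H]1C(=O)OC(=O)C[C@@H]12 | intermediate
13 | 12-(1,3-dioxoisoindolin-2-yl) ester of triacid 11 (C17 and C19 acids free) | C[C@]12CCC[C@](C)(C(=O)O)[C@@H]1CC[C@@H](C(=O)O)[C@@H]2CC(=O)ON1C(=O)c2ccccc2C1=O | intermediate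
14 | allyl diethylphosphonoacetate | C=CCOC(=O)CP(=O)(OCC)OCC | starting material
15 | allyl 2-(diethoxyphosphoryl)-3-hydroxypropanoate | C=CCOC(=O)C(CO)P(=O)(OCC)OCC | intermediate
16 | allyl 2-(diethoxyphosphoryl)acrylate | C=CCOC(=O)C(=C)P(=O)(OCC)OCC | intermediate
17 | (1,2,4-trioxolan-3-yl)methyl 2-(diethoxyphosphoryl)acrylate (ozonide) | C=C(C(=O)OCC1OCOO1)P(=O)(OCC)OCC | intermediate
18 | 2-oxoethyl 2-(diethoxyphosphoryl)acrylate | C=C(C(=O)OCC=O)P(=O)(OCC)OCC | intermediate
19 | 2-oxoethyl 2-(diethoxyphosphoryl)-4-[(1S,2R,4aR,5S,8aR)-2,5-dicarboxy-5,8a-dimethyldecahydronaphthalen-1-yl]butanoate (C13 epimers) | C[C@]12CCC[C@](C)(C(=O)O)[C@@H]1CC[C@@H](C(=O)O)[C@@H]2CCC(C(=O)OCC=O)P(=O)(OCC)OCC | intermediate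
20 | (1S,4aR,5S,6R,8aR)-1,4a-dimethyl-5-[2-(2-oxo-2,5-dihydrofuran-3-yl)ethyl]decahydronaphthalene-1,6-dicarboxylic acid | C[C@]12CCC[C@](C)(C(=O)O)[C@@H]1CC[C@@H](C(=O)O)[C@@H]2CCC1=CCOC1=O | target

**Step count and risks**

Total step count: 10 (steps 1–7 and 10 in the main line, steps 8 and 9 for the acceptor).
Longest linear sequence: 8 steps (steps 1–7, then step 10).

Steps most likely to fail:

1. Step 10 (proposed new method). The C11 radical may be quenched by hydrogen-atom transfer before it adds. The aldehyde ester may oligomerise under base. Intermolecular Michael addition of the C13 carbanion may outrun ring closure. The fallback closes the same C13=C14 bond by ring-closing metathesis, with known chemistry only, and sets out from 13. Allyl acrylate would be hydroxymethylated (paraformaldehyde, DABCO, aqueous dioxane; Baylis–Hillman reaction) to allyl 2-(hydroxymethyl)acrylate F1 and brominated (PBr3, Et2O, 0 °C) to allyl 2-(bromomethyl)acrylate F2. Photoreductive decarboxylation of 13 (Ru(bpy)3(PF6)2, Hantzsch ester, NaHCO3, DMA, blue LEDs) in the presence of F2 should give, by radical addition and β-scission of bromide, allyl 2-methylene-4-(decalinyl)butanoate diacid F3. Treatment of F3 with the second-generation Grubbs catalyst (H2IMes)(PCy3)Cl2Ru=CHPh in CH2Cl2 at 40 °C should close the butenolide with loss of ethylene, and the fallback comes back to the route at 20.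

2. Step 9. Ozone may also attack the acceptor alkene, and the aldehyde-bearing acrylate may polymerise or hydrate on handling. The fallback postpones the unveiling of the aldehyde until no acceptor alkene is left. It sets out from 16 (with 13): Giese addition under the photoreductive conditions of step 10 (Ru(bpy)3(PF6)2, Hantzsch ester, DMA, blue LEDs) should give allyl 2-(diethoxyphosphoryl)-4-(decalinyl)butanoate diacid F4. Ozonolysis of its allyl group (O3, CH2Cl2/MeOH, −78 °C; Me2S) then comes back to the route at 19, which is cyclised with LiCl/DBU as in the second stage of step 10.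

3. Step 4. The kinetic enolisation may not discriminate C13 from C11 well enough, and the bis-silylated product is sensitive to hydrolysis. The fallback replaces enolate chemistry by halogenation under thermodynamic enol control and sets out from 6. Phenyltrimethylammonium tribromide in THF at 0 °C should give 13α-bromo-12-oxo-8β,9α-podocarpan-19-oic acid F5 (equatorial bromide). Dehydrobromination with LiBr/Li2CO3 in DMF at 120 °C then comes back to the route at 8, bypassing 7.

Further compounds
F1 | step 10 | allyl 2-(hydroxymethyl)acrylate | C=CCOC(=O)C(=C)CO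
F2 | step 10 | allyl 2-(bromomethyl)acrylate | C=CCOC(=O)C(=C)CBr
F3 | step 10 | allyl 2-methylene-4-[(1S,2R,4aR,5S,8aR)-2,5-dicarboxy-5,8a-dimethyldecahydronaphthalen-1-yl]butanoate | C[C@]12CCC[C@](C)(C(=O)O)[C@@H]1CC[C@@H](C(=O)O)[C@@H]2CCC(=C)C(=O)OCC=C
F4 | step 9 | allyl 2-(diethoxyphosphoryl)-4-[(1S,2R,4aR,5S,8aR)-2,5-dicarboxy-5,8a-dimethyldecahydronaphthalen-1-yl]butanoate (C13 epimers) | C[C@]12CCC[C@](C)(C(=O)O)[C@@H]1CC[C@@H](C(=O)O)[C@@H]2CCC(C(=O)OCC=C)P(=O)(OCC)OCC
F5 | step 4 | 13α-bromo-12-oxo-8β,9α-podocarpan-19-oic acid | C[C@]12CCC[C@](C)(C(=O)O)[C@@H]1CC[C@H]1C[C@@H](Br)C(=O)C[C@@H]12
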